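**Retrosynthetic overview**
1. Dicitrinone I ⇒ the C2-symmetric 7,7'-methylenebis(isochroman-6,8-diol). One half loses C1–H and the 8-OH hydrogen in a last-step dehydrogenation to the quinone methide.
2. Dimer ⇒ two molecules of the tris-MOM ether of (2R,3S)-3-(3,5-dihydroxy-2-methylphenyl)butan-2-ol. The C1–C8a bonds form first (oxa-Pictet–Spengler), then C7–CH2–C7' (Friedel–Crafts). All three CH2 units come from the MOM groups.
3. Monomer ⇒ aryl bromide (Br → CH3) ⇒ C4–C4a bond by the key step. This is an electrophile-triggered 1,2-shift of a sec-alkyl group from boron to the aryl ipso carbon, from 3,5-bis(MOMO)phenyllithium and (2R,3R)-2,3-bis(Bpin)butane.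
4. Aryl iodide ⇒ resorcinol (MOM protection, C–H borylation/iodination). Bis(boronate) ⇒ (E)-but-2-ene, where enantioselective diboration sets all four stereocentres.
5. Ring order: the benzene rings are bought, both dihydropyran rings close together in the cascade, the methylene bridge follows, and one isochroman is oxidised last.

Target as read from the SMILES: both halves are (3R,4S) with trans-3,4-dimethyl groups. The left half is the 6-hydroxy-8-oxo quinone methide, the right half is the 1H-isochroman-6,8-diol, and they are joined C7–CH2–C7'.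

Assumption: (S)-Quinap is taken as the ligand antipode that gives (2R,3R)-7. The sense is checked once by oxidising an aliquot of 7 to butane-2,3-diol against commercial (2R,3R)-diol, and (R)-Quinap is used if it is opposite.

**Step 1**
Reactants: 1 resorcinol
Product: 2 1,3-bis(methoxymethoxy)benzene
Conditions: MOMCl (2.5 equiv), i-Pr2NEt (3 equiv), CH2Cl2, 0 °C to rt
Reagents that add atoms: chloromethyl methyl ether COCCl
Why: Williamson-type O-alkylation (MOM protection) of both phenols, with no stereocentre involved, and the MOM carbons are used later as C1 building blocks.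

**Step 2**
Reactants: 2 1,3-bis(methoxymethoxy)benzene
Product: 4 1-iodo-3,5-bis(methoxymethoxy)benzene, via aryl pinacol boronate 3 (not isolated)
Conditions: [Ir(OMe)(cod)]2 (1 mol %), dtbpy (2 mol %), B2pin2 (1.0 equiv), THF, 80 °C; then CuI (10 mol %), 1,10-phenanthroline (20 mol %), KI (1.5 equiv), MeOH/H2O, air, 80 °C
Reagents that add atoms: bis(pinacolato)diboron CC1(C)OB(OC1(C)C)B1OC(C)(C)C(C)(C)O1 (Bpin of 3 only); potassium iodide [K+].[I-]
Why: Sterically controlled Ir-catalysed C–H borylation reaches only C5, the one C–H without an ortho substituent, and Cu-catalysed iododeboronation then swaps Bpin for iodine under near-neutral conditions that MOM ethers survive.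

**Step 3**
Reactants: 5 (E)-but-2-ene
Product: 7 2,2'-[(2R,3R)-butane-2,3-diyl]bis(4,4,5,5-tetramethyl-1,3,2-dioxaborolane), via bis(catecholboronate) 6 (not isolated)
Conditions: Rh(acac)(nbd) (5 mol %), (S)-Quinap (5 mol %), B2cat2 (1.0 equiv), 5 (3 equiv), THF, sealed tube, rt; then pinacol (2.5 equiv), rt
Reagents that add atoms: bis(catecholato)diboron B1(Oc2ccccc2O1)B1Oc2ccccc2O1; pinacol CC(C)(O)C(C)(C)O
Why: In this Rh-catalysed enantioselective alkene diboration, syn addition of B–B to the trans alkene gives only the C2-symmetric threo isomer and the ligand picks the alkene face, so both stereocentres (later C3 and C4 of each half) are set here before transesterification to the robust pinacol ester.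

**Step 4 (key step)**
Reactants: 4 1-iodo-3,5-bis(methoxymethoxy)benzene; 7 (2R,3R)-2,3-bis(Bpin)butane
Product: 12 (2R,3S)-3-[2-bromo-3,5-bis(methoxymethoxy)phenyl]butan-2-ol, via aryllithium 8 (not isolated), via boronate complex 9 (not isolated), via coupled boronic ester 10 (not isolated), via bromoaryl boronic ester 11 (not isolated)
Conditions: 4, t-BuLi (2.0 equiv), THF, −78 °C; 7 (1.1 equiv), −78 °C; NBS (1.1 equiv), −78 °C; NBS (1.05 equiv), 0 °C; then 2 M NaOH, 30% H2O2, 0 °C to rt
Reagents that add atoms: N-bromosuccinimide O=C1CCC(=O)N1Br; hydrogen peroxide OO; tert-butyllithium [Li]C(C)(C)C (lithium of 8 and 9 only)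
Why: Proposed new method: 8 adds to one of the two homotopic borons of C2-symmetric 7, so only one mono-ate complex 9 can form; NBS then brominates the ring ortho or para to boron (positions activated by both OMOM groups), and the arenium ion is quenched by a 1,2-shift of the sec-alkyl group from boron to the ipso carbon with retention at the migrating carbon; loss of Br and Bpin rearomatises to 10, which forms the C4–C4a bond and fixes C4, while the untouched second C–B bond serves as latent C3–OH (oxidised with retention, the benzylic descriptor changing from R to S only through CIP priorities) and the second equivalent of NBS brominates the position ortho to the new side chain and para to OMOM; the closest known reaction type is the electrophile-induced enantiospecific sp2–sp3 coupling of mono secondary boronic esters with 3,5-dialkoxyaryllithiums, which has not been shown on a vicinal bis(boronic ester).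

**Step 5**
Reactants: 12 (2R,3S)-3-[2-bromo-3,5-bis(methoxymethoxy)phenyl]butan-2-ol
Product: 15 1,5-bis(methoxymethoxy)-3-[(2S,3R)-3-(methoxymethoxy)butan-2-yl]-2-methylbenzene, via dilithio species 13 (not isolated), via lithium alkoxide 14 (not isolated)
Conditions: t-BuLi (3.1 equiv), THF, −78 °C; MeI (1.1 equiv), −78 to −30 °C; MOMCl (1.5 equiv), −30 °C to rt
Reagents that add atoms: iodomethane CI; chloromethyl methyl ether COCCl; tert-butyllithium [Li]C(C)(C)C (lithium of 13 and 14 only)
Why: Bromine–lithium exchange followed by electrophilic methylation works because the OMOM-chelated aryllithium takes MeI far faster than the lithium alkoxide does, the alkoxide is then capped by MOMCl, and no stereocentre is touched.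

**Step 6**
Reactants: 15 tris-MOM ether (two molecules)
Product: 18 7,7'-methylenebis[(3R,4S)-3,4,5-trimethyl-3,4-dihydro-1H-isochromene-6,8-diol], via monomeric isochroman-6,8-diol 16 (not isolated), via methoxymethyl monomer 17 (not isolated)
Conditions: TsOH·H2O (20 mol %), CH2Cl2/HFIP 4:1 (0.02 M), 0 °C to rt, then 40 °C, sealed flask
Reagents that add atoms: none
Why: Acid ionises the alkyl MOM ether to an oxocarbenium ion that closes on the only free position ortho to the side chain (oxa-Pictet–Spengler cyclisation of a MOM ether), and the cleaved aryl MOM groups re-enter as C1 electrophile at C7, the last nucleophilic carbon, so the phenol–formaldehyde-type Friedel–Crafts condensation must stop at the C7–CH2–C7' dimer; no stereocentre is touched and any minor enantiomer ends up mainly in the separable heterochiral diastereomer.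

**Step 7**
Reactants: 18 symmetric dimer
Product: 19 Dicitrinone I
Conditions: DDQ (1.0 equiv, slow addition), THF, 0 °C
Reagents that add atoms: none
Why: In this DDQ dehydrogenation of a phenolic benzylic ether to a quinone methide, hydride leaves from C1–H (alpha to the ring oxygen and ortho/para to two OH groups), loss of the 8-OH proton gives the push–pull vinylogous-ester quinone methide, the oxidised half is electron-poor so one equivalent stops mainly at mono-oxidation, and C3 and C4 are untouched.

**Compound list**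
1 | resorcinol (benzene-1,3-diol) | Oc1cccc(O)c1 | starting material
2 | 1,3-bis(methoxymethoxy)benzene | COCOc1cccc(OCOC)c1 | intermediate
3 | 2-[3,5-bis(methoxymethoxy)phenyl]-4,4,5,5-tetramethyl-1,3,2-dioxaborolane | COCOc1cc(OCOC)cc(B2OC(C)(C)C(C)(C)O2)c1 | intermediate
4 | 1-iodo-3,5-bis(methoxymethoxy)benzene | COCOc1cc(I)cc(OCOC)c1 | intermediate
5 | (E)-but-2-ene | C/C=C/C | starting material
6 | 2,2'-[(2R,3R)-butane-2,3-diyl]bis(1,3,2-benzodioxaborole) | B1(Oc2ccccc2O1)[C@H](C)[C@H](B1Oc2ccccc2O1)C | intermediate
7 | 2,2'-[(2R,3R)-butane-2,3-diyl]bis(4,4,5,5-tetramethyl-1,3,2-dioxaborolane) | CC1(C)OB(OC1(C)C)[C@H](C)[C@H](B1OC(C)(C)C(C)(C)O1)C | intermediate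
8 | [3,5-bis(methoxymethoxy)phenyl]lithium | [Li]c1cc(OCOC)cc(OCOC)c1 | intermediate
9 | lithium [3,5-bis(methoxymethoxy)phenyl](pinacolato)[(2R,3R)-3-(4,4,5,5-tetramethyl-1,3,2-dioxaborolan-2-yl)butan-2-yl]borate | [Li+].CC1(C)O[B-](OC1(C)C)(c1cc(OCOC)cc(OCOC)c1)[C@H](C)[C@H](B1OC(C)(C)C(C)(C)O1)C | intermediate
10 | 2-{(2R,3R)-3-[3,5-bis(methoxymethoxy)phenyl]butan-2-yl}-4,4,5,5-tetramethyl-1,3,2-dioxaborolane | CC1(C)OB(OC1(C)C)[C@H](C)[C@H](c1cc(OCOC)cc(OCOC)c1)C | intermediate
11 | 2-{(2R,3R)-3-[2-bromo-3,5-bis(methoxymethoxy)phenyl]butan-2-yl}-4,4,5,5-tetramethyl-1,3,2-dioxaborolane | CC1(C)OB(OC1(C)C)[C@H](C)[C@H](c1cc(OCOC)cc(OCOC)c1Br)C | intermediate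
12 | (2R,3S)-3-[2-bromo-3,5-bis(methoxymethoxy)phenyl]butan-2-ol | O[C@H](C)[C@H](c1cc(OCOC)cc(OCOC)c1Br)C | intermediate
13 | O,C-dilithio derivative of 12 (lithium alkoxide, aryl-Li in place of Br) | [Li]O[C@H](C)[C@H](c1cc(OCOC)cc(OCOC)c1[Li])C | intermediate
14 | lithium (2R,3S)-3-[3,5-bis(methoxymethoxy)-2-methylphenyl]butan-2-olate | [Li]O[C@H](C)[C@H](c1cc(OCOC)cc(OCOC)c1C)C | intermediate
15 | 1,5-bis(methoxymethoxy)-3-[(2S,3R)-3-(methoxymethoxy)butan-2-yl]-2-methylbenzene | COCO[C@H](C)[C@H](c1cc(OCOC)cc(OCOC)c1C)C | intermediate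
16 | (3R,4S)-3,4,5-trimethyl-3,4-dihydro-1H-isochromene-6,8-diol | c1c(O)c(C)c2c(c1O)CO[C@H](C)[C@H]2C | intermediate
17 | (3R,4S)-7-(methoxymethyl)-3,4,5-trimethyl-3,4-dihydro-1H-isochromene-6,8-diol | COCc1c(O)c(C)c2c(c1O)CO[C@H](C)[C@H]2C | intermediate
18 | 7,7'-methylenebis[(3R,4S)-3,4,5-trimethyl-3,4-dihydro-1H-isochromene-6,8-diol] | C(c1c(O)c(C)c2c(c1O)CO[C@H](C)[C@H]2C)c1c(O)c(C)c2c(c1O)CO[C@H](C)[C@H]2C | intermediate
19 | Dicitrinone I, (3R,4S)-7-{[(3R,4S)-6,8-dihydroxy-3,4,5-trimethyl-3,4-dihydro-1H-isochromen-7-yl]methyl}-6-hydroxy-3,4,5-trimethyl-4,8-dihydro-3H-isochromen-8-one | CC1=C2C(=CO[C@H](C)[C@H]2C)C(=O)C(Cc2c(O)c(C)c3c(c2O)CO[C@H](C)[C@H]3C)=C1O | target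

**Totals**
Total steps: 7. Longest linear sequence: 6 steps (1 → 2 → 4 → 12 → 15 → 18 → 19).

**Three steps most likely to fail**

Step 4 (the proposed new step).
- Risks: NBS may attack the sp3 C–B bond of 9, which leads to a beta-bromo boronate and loss of butene. A double ate complex may form. The second bromination may be unselective.
- Fallback (known chemistry): it sets out from 4 and comes back at 12. Iodine–magnesium exchange of 4 with i-PrMgCl·LiCl (THF, −20 °C) gives [3,5-bis(methoxymethoxy)phenyl]magnesium chloride F1. With CuI (10 mol %), F1 opens purchased (2S,3S)-2,3-dimethyloxirane F2 by SN2 attack with inversion to give the erythro alcohol (2S,3S)-3-[3,5-bis(methoxymethoxy)phenyl]butan-2-ol F3. Mitsunobu inversion (4-nitrobenzoic acid, PPh3, DIAD) gives (2R,3S)-3-[3,5-bis(methoxymethoxy)phenyl]butan-2-yl 4-nitrobenzoate F4. Methanolysis (K2CO3, MeOH) gives the threo alcohol (2R,3S)-3-[3,5-bis(methoxymethoxy)phenyl]butan-2-ol F5, and NBS (MeCN, 0 °C) brominates ortho to the side chain to give 12.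

Step 6.
- Risks: an external benzylic cation may attack C8a of a molecule that has not yet cyclised, giving wrongly bridged oligomers. Benzodioxin by-products may form from the surplus C1 units.
- Fallback: it sets out from 15 and comes back at 18, with each bond made in a separate, directed operation. HCl in MeOH removes all three MOM groups, and the solvent traps the C1 units as the acetal, to give (2R,3S)-3-(3,5-dihydroxy-2-methylphenyl)butan-2-ol F6. A separate oxa-Pictet–Spengler reaction (dimethoxymethane, TsOH, high dilution) gives 16, now isolated. Half of 16 is converted with dimethylmethyleneiminium iodide into the Mannich base (3R,4S)-7-[(dimethylamino)methyl]-3,4,5-trimethyl-3,4-dihydro-1H-isochromene-6,8-diol F7. Heating F7 with the other half of 16 (toluene, 100 °C) releases an o-quinone methide that is captured at C7 to give 18.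

Step 7.
- Risks: hydride abstraction may occur at the diarylmethane CH2 instead of C1, both halves may be oxidised, and mono-oxidation has a statistical ceiling.
- Fallback: it sets out from 15 and comes back at 19. It avoids any late oxidation by bringing the higher oxidation level in with the C1 reagent. The triol (2R,3S)-3-(3,5-dihydroxy-2-methylphenyl)butan-2-ol F6 is made from 15 as above. Treatment with HC(OEt)3 and TFA gives decarboxycitrinin, (3R,4S)-6-hydroxy-3,4,5-trimethyl-4,8-dihydro-3H-isochromen-8-one F8. The Mannich base (3R,4S)-7-[(dimethylamino)methyl]-3,4,5-trimethyl-3,4-dihydro-1H-isochromene-6,8-diol F7 is made from 16 as above. Heating F7 with F8 (dioxane, 80 °C) generates its o-quinone methide, which is captured by C7 of F8 (the carbon between the enol and the ketone) to give 19 directly.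

**Further compounds**
F1 | step 4 | [3,5-bis(methoxymethoxy)phenyl]magnesium chloride | COCOc1cc([Mg]Cl)cc(OCOC)c1
F2 | step 4 | (2S,3S)-2,3-dimethyloxirane | C[C@@H]1O[C@H]1C
F3 | step 4 | (2S,3S)-3-[3,5-bis(methoxymethoxy)phenyl]butan-2-ol | O[C@@H](C)[C@H](c1cc(OCOC)cc(OCOC)c1)C
F4 | step 4 | (2R,3S)-3-[3,5-bis(methoxymethoxy)phenyl]butan-2-yl 4-nitrobenzoate | O=C(c1ccc(cc1)[N+](=O)[O-])O[C@H](C)[C@H](c1cc(OCOC)cc(OCOC)c1)C
F5 | step 4 | (2R,3S)-3-[3,5-bis(methoxymethoxy)phenyl]butan-2-ol | O[C@H](C)[C@H](c1cc(OCOC)cc(OCOC)c1)C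
F6 | step 6 | (2R,3S)-3-(3,5-dihydroxy-2-methylphenyl)butan-2-ol | O[C@H](C)[C@H](c1cc(O)cc(O)c1C)C
F7 | step 6 | (3R,4S)-7-[(dimethylamino)methyl]-3,4,5-trimethyl-3,4-dihydro-1H-isochromene-6,8-diol | CN(C)Cc1c(O)c(C)c2c(c1O)CO[C@H](C)[C@H]2C
F8 | step 7 | decarboxycitrinin, (3R,4S)-6-hydroxy-3,4,5-trimethyl-4,8-dihydro-3H-isochromen-8-one | CC1=C2C(=CO[C@H](C)[C@H]2C)C(=O)C=C1O
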